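**Retrosynthetic overview**
- Last, the C-5 methoxymethyl (MOM) acetal is hydrolysed. Before that, the C-8–aryl bond is made by Friedel–Crafts opening of a trans-phenyl epoxide at its benzylic carbon (inversion) by flavanone C-6 of bought (2S)-pinocembrin, which brings the chromanone ring intact.
- The epoxy lactone comes from ring-closing metathesis of an acrylate onto a vinyl group; the dihydropyranone is the second and last ring built.
- The epoxide comes from reagent-controlled Shi epoxidation of the styryl alkene of a triene ester; the oxirane is the first ring built.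
- The syn C-5/C-6 dioxygen pattern comes from Brown (Z)-γ-alkoxyallylboration of cinnamaldehyde; acryloyl chloride supplies C-2/C-3.

Assumption: C-2 to C-8 denote the styryl-lactone carbons (C-2 lactone carbonyl, C-7 carbinol, C-8 benzhydryl carbon); allyl MOM ether, (+)-Ipc2BOMe, (2S)-pinocembrin and the L-fructose-derived Shi ketone are taken as purchasable.

**Route**

Step 1
Reactants: 1 3-(methoxymethoxy)prop-1-ene (allyl MOM ether); 2 (+)-B-methoxydiisopinocampheylborane [(+)-Ipc2BOMe]; 3 (E)-cinnamaldehyde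
Product: 8 (3S,4S,E)-4-(methoxymethoxy)-1-phenylhexa-1,5-dien-3-ol, via allyllithium 4 (not isolated), via borate complex 5 (not isolated), via Z-alkoxyallylborane 6 (not isolated), via borinate ester 7 (not isolated)
Conditions: 1, s-BuLi, THF, −78 °C; 2, −78 °C; BF3·OEt2; 3, −78 °C, 3 h; then NaOH, H2O2, 0 °C → rt
Reagents that add atoms: none
Why: Brown asymmetric γ-alkoxyallylboration: the chelated (Z)-alkoxyallyl anion is trapped on boron, the chair (Zimmerman–Traxler) transition state of 6 turns the Z geometry into the syn C-5/C-6 relationship, and the isopinocampheyl groups derived from (−)-α-pinene send the allyl unit to the Re face of the aldehyde, giving (3S,4S) (C-6 and C-5 of the target).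

Step 2
Reactants: 8 (3S,4S,E)-4-(methoxymethoxy)-1-phenylhexa-1,5-dien-3-ol; 9 acryloyl chloride
Product: 10 (3S,4S,E)-4-(methoxymethoxy)-1-phenylhexa-1,5-dien-3-yl acrylate
Conditions: Et3N, DMAP (4-(dimethylamino)pyridine, cat.), CH2Cl2, 0 °C
Reagents that add atoms: none
Why: Nucleophilic acyl substitution (O-acylation) of the secondary allylic alcohol installs C-2/C-3 of the lactone without touching either stereocentre.

Step 3
Reactants: 10 (3S,4S,E)-4-(methoxymethoxy)-1-phenylhexa-1,5-dien-3-yl acrylate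
Product: 11 (1R,2S)-2-(methoxymethoxy)-1-[(2R,3S)-3-phenyloxiran-2-yl]but-3-en-1-yl acrylate
Conditions: L-fructose-derived Shi ketone 1,2:4,5-di-O-isopropylidene-β-L-erythro-2,3-hexodiulo-2,6-pyranose (C12H18O6, 0.3 equiv), Oxone (2KHSO5·KHSO4·K2SO4), K2CO3, Bu4NHSO4, MeCN/CH2(OMe)2/aq. Na2B4O7 buffer (pH 10.5), 0 °C
Reagents that add atoms: Oxone (active oxidant potassium peroxymonosulfate, KHSO5), [K+].[O-]S(=O)(=O)OO
Why: Shi asymmetric epoxidation: the chiral dioxirane formed from the ketone and KHSO5 transfers oxygen through a spiro transition state only to the electron-rich trans-styryl alkene (the monosubstituted vinyl and the electron-poor acrylate are much slower), and the L-series ketone gives the (S,S)-sense trans-epoxide, i.e. the (2R,3S)-oxirane that fixes C-7 and pre-sets C-8 for inversion.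

Step 4
Reactants: 11 (1R,2S)-2-(methoxymethoxy)-1-[(2R,3S)-3-phenyloxiran-2-yl]but-3-en-1-yl acrylate
Product: 12 (5S,6R)-5-(methoxymethoxy)-6-[(2R,3S)-3-phenyloxiran-2-yl]-5,6-dihydro-2H-pyran-2-one
Conditions: second-generation Grubbs catalyst (H2IMes)(PCy3)Cl2Ru=CHPh (5 mol%), CH2Cl2 (5 mM), 40 °C
Reagents that add atoms: none
Why: Ring-closing metathesis: the ruthenium alkylidene loads on the terminal vinyl group and closes the six-membered α,β-unsaturated lactone onto the acrylate with loss of ethene, giving the ring-enforced Z-alkene with no stereocentre touched; epoxide and acetal are inert.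

Step 5
Reactants: 12 (5S,6R)-5-(methoxymethoxy)-6-[(2R,3S)-3-phenyloxiran-2-yl]-5,6-dihydro-2H-pyran-2-one; 13 (2S)-pinocembrin
Product: 14 (2S)-5,7-dihydroxy-6-{(1S,2R)-2-hydroxy-2-[(2S,3S)-3-(methoxymethoxy)-6-oxo-3,6-dihydro-2H-pyran-2-yl]-1-phenylethyl}-2-phenylchroman-4-one
Conditions: (CF3)2CHOH (HFIP), 0 °C → rt, flavanone in threefold excess
Reagents that add atoms: none
Why: Friedel–Crafts alkylation by epoxide opening, a pure addition in which the aryl hydrogen ends on the epoxide oxygen: HFIP activates the oxirane by hydrogen bonding and the phloroglucinol-type ring of the flavanone attacks benzylic C-8 anti to the C–O bond (SN2-like, inversion), giving the (8S) benzhydryl centre and the free (7R) hydroxyl; bonding is expected mainly through flavanone C-6, the position between the two hydroxyls, with the C-8-linked isomer removed by chromatography, the surplus flavanone is recovered unchanged, and flavanone C-2 is untouched under these non-basic conditions.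

Step 6
Reactants: 14 (2S)-5,7-dihydroxy-6-{(1S,2R)-2-hydroxy-2-[(2S,3S)-3-(methoxymethoxy)-6-oxo-3,6-dihydro-2H-pyran-2-yl]-1-phenylethyl}-2-phenylchroman-4-one
Product: 15 (2S)-5,7-dihydroxy-6-{(1S,2R)-2-hydroxy-2-[(2R,3S)-3-hydroxy-6-oxo-3,6-dihydro-2H-pyran-2-yl]-1-phenylethyl}-2-phenylchroman-4-one (CNP0136207.1)
Conditions: 3 M aq. HCl/THF (1:3), 40 °C
Reagents that add atoms: none
Why: Acid-catalysed acetal hydrolysis (MOM removal) frees the C-5 hydroxyl without breaking any bond to a stereocentre; dilute aqueous acid spares the lactone, the flavanone and the benzhydryl C–C bond, and base, which would translactonise the 5-hydroxy lactone and open the flavanone, is avoided.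

**Compound list**

1 | 3-(methoxymethoxy)prop-1-ene (allyl MOM ether) | C=CCOCOC | starting material
2 | (+)-B-methoxydiisopinocampheylborane, (+)-Ipc2BOMe, from (−)-α-pinene, boron on the (1S,2R,3S,5S)-isopinocampheyl carbons | COB([C@H]1C[C@H]2C[C@@H]([C@@H]1C)C2(C)C)[C@H]1C[C@H]2C[C@@H]([C@@H]1C)C2(C)C | starting material
3 | (E)-cinnamaldehyde | O=C/C=C/c1ccccc1 | starting material
4 | (Z)-3-(methoxymethoxy)allyllithium | [Li+].[CH2-]/C=C\OCOC | intermediate
5 | lithium methoxy[(Z)-3-(methoxymethoxy)allyl]diisopinocampheylborate | [Li+].COCO/C=C\C[B-](OC)([C@H]1C[C@H]2C[C@@H]([C@@H]1C)C2(C)C)[C@H]1C[C@H]2C[C@@H]([C@@H]1C)C2(C)C | intermediate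
6 | [(Z)-3-(methoxymethoxy)allyl]diisopinocampheylborane | COCO/C=C\CB([C@H]1C[C@H]2C[C@@H]([C@@H]1C)C2(C)C)[C@H]1C[C@H]2C[C@@H]([C@@H]1C)C2(C)C | intermediate
7 | diisopinocampheylborinate (O-boryl ether) of 8 | C=C[C@H](OCOC)[C@H](/C=C/c1ccccc1)OB([C@H]1C[C@H]2C[C@@H]([C@@H]1C)C2(C)C)[C@H]1C[C@H]2C[C@@H]([C@@H]1C)C2(C)C | intermediate
8 | (3S,4S,E)-4-(methoxymethoxy)-1-phenylhexa-1,5-dien-3-ol | C=C[C@H](OCOC)[C@H](/C=C/c1ccccc1)O | intermediate
9 | acryloyl chloride | C=CC(=O)Cl | starting material
10 | (3S,4S,E)-4-(methoxymethoxy)-1-phenylhexa-1,5-dien-3-yl acrylate | C=C[C@H](OCOC)[C@H](/C=C/c1ccccc1)OC(=O)C=C | intermediate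
11 | (1R,2S)-2-(methoxymethoxy)-1-[(2R,3S)-3-phenyloxiran-2-yl]but-3-en-1-yl acrylate | C=C[C@H](OCOC)[C@H]([C@@H]1O[C@H]1c1ccccc1)OC(=O)C=C | intermediate
12 | (5S,6R)-5-(methoxymethoxy)-6-[(2R,3S)-3-phenyloxiran-2-yl]-5,6-dihydro-2H-pyran-2-one | O=C1C=C[C@H](OCOC)[C@H]([C@@H]2O[C@H]2c2ccccc2)O1 | intermediate
13 | (2S)-pinocembrin, (2S)-5,7-dihydroxy-2-phenylchroman-4-one | O=C1C[C@@H](c2ccccc2)Oc2cc(O)cc(O)c12 | starting material
14 | (2S)-5,7-dihydroxy-6-{(1S,2R)-2-hydroxy-2-[(2S,3S)-3-(methoxymethoxy)-6-oxo-3,6-dihydro-2H-pyran-2-yl]-1-phenylethyl}-2-phenylchroman-4-one (5-O-MOM ether of the target; the pyran C-2 descriptor differs from the target only through CIP priorities) | O=C1C=C[C@H](OCOC)[C@H]([C@H](O)[C@@H](c2ccccc2)c2c(O)cc3c(c2O)C(=O)C[C@@H](c2ccccc2)O3)O1 | intermediate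
15 | (2S)-5,7-dihydroxy-6-{(1S,2R)-2-hydroxy-2-[(2R,3S)-3-hydroxy-6-oxo-3,6-dihydro-2H-pyran-2-yl]-1-phenylethyl}-2-phenylchroman-4-one (CNP0136207.1) | O=C1C=C[C@H](O)[C@H]([C@H](O)[C@@H](c2ccccc2)c2c(O)cc3c(c2O)C(=O)C[C@@H](c2ccccc2)O3)O1 | target

**Totals**

Total step count: 6. Longest linear sequence: 6 steps (3 → 8 → 10 → 11 → 12 → 14 → 15).

**Three steps most likely to fail**

Step 5 (Friedel–Crafts epoxide arylation). The risks are a mixture of flavanone C-6 and C-8 adducts, erosion of inversion at the benzylic carbon, and interference by the C-5 acetal oxygen that the ring holds cis to the side chain (ether closure onto C-8). The fallback forms the aryl–C-8 bond before the lactone exists. It sets out from 11 and 13: the same HFIP arylation on the conformationally free epoxy acrylate gives the acyclic adduct F1, and the flavanone regioisomer is separated at this cheaper stage. Ring-closing metathesis of F1 with the second-generation Grubbs catalyst, which tolerates free phenols, comes back to the route at 14. This fallback does not by itself change the C-6/C-8 preference of pinocembrin.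

Step 3 (Shi epoxidation). The risks are insufficient diastereoselectivity, acrylate loss at pH 10.5, and over-oxidation of the vinyl group. The fallback takes both epoxide centres from the chiral pool instead of creating them. It sets out from 6 (made from 1 and 2 as in step 1). Bought (2S,3S)-3-phenylglycidol F2 is oxidised with Dess–Martin periodinane/NaHCO3 to (2R,3S)-3-phenyloxirane-2-carbaldehyde F3. Reagent 6 adds to F3 at −78 °C to give the borinate F4 and, after NaOH/H2O2, the epoxy alcohol F5. This addition is reagent-controlled and opposes the Felkin preference of the epoxy aldehyde. Acylation of F5 with 9 as in step 2 comes back to the route at 11.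

Step 4 (ring-closing metathesis). The risks are slow initiation at the allylic-acetal olefin, oligomerisation, and ruthenium hydride isomerisation. The fallback closes the ring by olefination instead. It sets out from 8: DCC/DMAP esterification with diethylphosphonoacetic acid F6 gives the phosphonoacetate F7. The epoxidation of step 3 then gives the epoxide F8. Ozonolysis (O3, CH2Cl2, −78 °C; Me2S) of the one remaining alkene gives the aldehyde F9. Intramolecular Horner–Wadsworth–Emmons reaction (LiCl, i-Pr2NEt, MeCN) closes the Z-enoate lactone and comes back to the route at 12.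

**Further compounds**

F1 | step 5 | (1S,2S)-1-{(1R,2S)-2-[(2S)-5,7-dihydroxy-4-oxo-2-phenylchroman-6-yl]-1-hydroxy-2-phenylethyl}-2-(methoxymethoxy)but-3-en-1-yl acrylate | C=C[C@H](OCOC)[C@H]([C@H](O)[C@@H](c1ccccc1)c1c(O)cc2c(c1O)C(=O)C[C@@H](c1ccccc1)O2)OC(=O)C=C
F2 | step 3 | (2S,3S)-3-phenylglycidol | OC[C@@H]1O[C@H]1c1ccccc1
F3 | step 3 | (2R,3S)-3-phenyloxirane-2-carbaldehyde | O=C[C@@H]1O[C@H]1c1ccccc1
F4 | step 3 | diisopinocampheylborinate (O-boryl ether) of F5 | C=C[C@H](OCOC)[C@H]([C@@H]1O[C@H]1c1ccccc1)OB([C@H]1C[C@H]2C[C@@H]([C@@H]1C)C2(C)C)[C@H]1C[C@H]2C[C@@H]([C@@H]1C)C2(C)C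
F5 | step 3 | (1R,2S)-2-(methoxymethoxy)-1-[(2S,3S)-3-phenyloxiran-2-yl]but-3-en-1-ol | C=C[C@H](OCOC)[C@H]([C@@H]1O[C@H]1c1ccccc1)O
F6 | step 4 | diethylphosphonoacetic acid | OC(=O)CP(=O)(OCC)OCC
F7 | step 4 | (3S,4S,E)-4-(methoxymethoxy)-1-phenylhexa-1,5-dien-3-yl 2-(diethoxyphosphoryl)acetate | C=C[C@H](OCOC)[C@H](/C=C/c1ccccc1)OC(=O)CP(=O)(OCC)OCC
F8 | step 4 | (1R,2S)-2-(methoxymethoxy)-1-[(2R,3S)-3-phenyloxiran-2-yl]but-3-en-1-yl 2-(diethoxyphosphoryl)acetate | C=C[C@H](OCOC)[C@H]([C@@H]1O[C@H]1c1ccccc1)OC(=O)CP(=O)(OCC)OCC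
F9 | step 4 | (1S,2R)-2-(methoxymethoxy)-3-oxo-1-[(2R,3S)-3-phenyloxiran-2-yl]propyl 2-(diethoxyphosphoryl)acetate | O=C[C@H](OCOC)[C@H]([C@@H]1O[C@H]1c1ccccc1)OC(=O)CP(=O)(OCC)OCC
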